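**Retrosynthetic overview**
- Silandrin ⇒ its tri-O-benzyl ether (hydrogenolysis last) ⇒ an alkylidene β-keto ester, by decarboxylation and a catalyst-controlled intramolecular oxa-Michael addition. The pyranone ring is formed last and sets C2 (S).
- Key C–C bond (C2–C3 of the flavanone): Knoevenagel/aldol condensation of the A-ring β-keto ester (from phloroacetophenone by Claisen-type C-acylation) with a benzodioxane-6-carbaldehyde.
- Aldehyde ⇒ aryl bromide (Br/Li exchange, DMF) ⇒ trans-1,4-benzodioxane, the first ring, closed by acid-mediated benzylic C–O formation under thermodynamic trans control.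
- Cyclisation precursor ⇒ aryl Grignard plus an (R)-2-aryloxy-3-silyloxypropanal ⇒ Mitsunobu inversion of a methyl (S)-glycerate derivative with 5-bromo-2-(methoxymethoxy)phenol. This sets the CH–CH2OH centre (R) from the chiral pool.

Assumption: compounds 1, 5, 10 and 18 are bought; reagents, catalysts and solvents are named but not numbered.

**Step 1**
Reactants: 1 5-bromo-2-hydroxybenzaldehyde
Product: 2 5-bromo-2-(methoxymethoxy)benzaldehyde
Conditions: MOMCl, i-Pr2NEt, CH2Cl2, 0 °C → rt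
Reagents that add atoms: chloromethyl methyl ether (MOMCl), COCCl
Why: O-alkylation of the phenoxide by the reactive α-chloro ether (MOM protection); no stereocentre.

**Step 2**
Reactants: 2 5-bromo-2-(methoxymethoxy)benzaldehyde
Product: 4 5-bromo-2-(methoxymethoxy)phenol, via 5-bromo-2-(methoxymethoxy)phenyl formate 3 (not isolated)
Conditions: mCPBA, CH2Cl2, rt; aq NaHCO3 wash; then K2CO3 (cat.), MeOH, rt
Reagents that add atoms: mCPBA, O=C(OO)c1cccc(Cl)c1
Why: Baeyer–Villiger (Dakin-type) oxidation, in which the o-alkoxyaryl group migrates in preference to H, then formate methanolysis; this leaves the free OH meta to Br and the MOM-protected oxygen para to Br.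

**Step 3**
Reactants: 5 methyl (S)-2,2-dimethyl-1,3-dioxolane-4-carboxylate
Product: 6 methyl (S)-2,3-dihydroxypropanoate
Conditions: Dowex 50W (H+), MeOH–H2O, rt
Reagents that add atoms: none
Why: acid-catalysed acetal hydrolysis that does not touch the stereocentre or the methyl ester.

**Step 4**
Reactants: 6 methyl (S)-2,3-dihydroxypropanoate
Product: 7 methyl (S)-3-[(tert-butyldimethylsilyl)oxy]-2-hydroxypropanoate
Conditions: TBSCl (1.05 equiv), imidazole, CH2Cl2, 0 °C
Reagents that add atoms: tert-butyldimethylsilyl chloride, CC(C)(C)[Si](C)(C)Cl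
Why: selective silylation of the less hindered primary hydroxyl leaves the secondary α-hydroxy ester free for the Mitsunobu step.

**Step 5**
Reactants: 4 5-bromo-2-(methoxymethoxy)phenol; 7 methyl (S)-3-[(tert-butyldimethylsilyl)oxy]-2-hydroxypropanoate
Product: 8 methyl (R)-2-[5-bromo-2-(methoxymethoxy)phenoxy]-3-[(tert-butyldimethylsilyl)oxy]propanoate
Conditions: PPh3, DIAD, THF, 0 °C → rt
Reagents that add atoms: none
Why: Mitsunobu etherification of an α-hydroxy ester by a phenol is a clean SN2 process, so the (S)-alcohol gives the (R)-aryl ether, which becomes C3 (R) of the benzodioxane.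

**Step 6**
Reactants: 8 methyl (R)-2-[5-bromo-2-(methoxymethoxy)phenoxy]-3-[(tert-butyldimethylsilyl)oxy]propanoate
Product: 9 (R)-2-[5-bromo-2-(methoxymethoxy)phenoxy]-3-[(tert-butyldimethylsilyl)oxy]propanal
Conditions: DIBAL-H (1.1 equiv), CH2Cl2, −78 °C; MeOH, then Rochelle salt; crude product used at once
Reagents that add atoms: none
Why: partial ester reduction; the chelated aluminium hemiacetal of an α-alkoxy ester survives at −78 °C and releases the aldehyde only on work-up, so the α-centre is not exposed to base.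

**Step 7**
Reactants: 9 (R)-2-[5-bromo-2-(methoxymethoxy)phenoxy]-3-[(tert-butyldimethylsilyl)oxy]propanal; 10 1-(benzyloxy)-4-bromo-2-methoxybenzene
Product: 12 (1RS,2R)-1-[4-(benzyloxy)-3-methoxyphenyl]-2-[5-bromo-2-(methoxymethoxy)phenoxy]-3-[(tert-butyldimethylsilyl)oxy]propan-1-ol, via [4-(benzyloxy)-3-methoxyphenyl]magnesium bromide 11 (not isolated)
Conditions: 10, Mg, THF (I2 cat.), rt; then 9, THF, −78 → 0 °C; H2O
Reagents that add atoms: none
Why: Grignard 1,2-addition to the aldehyde (an aryl-Mg reagent does not exchange with the ring bromide); the new carbinol centre is formed as a mixture on purpose, because it is reset in step 8.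

**Step 8**
Reactants: 12 (1RS,2R)-1-[4-(benzyloxy)-3-methoxyphenyl]-2-[5-bromo-2-(methoxymethoxy)phenoxy]-3-[(tert-butyldimethylsilyl)oxy]propan-1-ol
Product: 14 [(2R,3R)-2-[4-(benzyloxy)-3-methoxyphenyl]-6-bromo-2,3-dihydro-1,4-benzodioxin-3-yl]methanol, via (1RS,2R)-1-[4-(benzyloxy)-3-methoxyphenyl]-2-(5-bromo-2-hydroxyphenoxy)propane-1,3-diol 13 (not isolated)
Conditions: conc. HCl (cat.), MeOH, 45 °C; evaporate; Amberlyst-15, CH2Cl2, rt
Reagents that add atoms: none
Why: acid removes the aryl MOM and the TBS group, then ionises the electron-rich benzylic alcohol (or its methyl ether), and the freed phenol traps the cation in an SN1 cyclisation; both carbinol epimers converge on the diequatorial trans ring (a cis isomer re-ionises and equilibrates), so C2 becomes R relative to the untouched C3 (R).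

**Step 9**
Reactants: 14 [(2R,3R)-2-[4-(benzyloxy)-3-methoxyphenyl]-6-bromo-2,3-dihydro-1,4-benzodioxin-3-yl]methanol
Product: 15 tert-butyl{[(2R,3R)-2-[4-(benzyloxy)-3-methoxyphenyl]-6-bromo-2,3-dihydro-1,4-benzodioxin-3-yl]methoxy}dimethylsilane
Conditions: TBSCl, imidazole, DMF, rt
Reagents that add atoms: tert-butyldimethylsilyl chloride, CC(C)(C)[Si](C)(C)Cl
Why: silylation of the primary alcohol removes the acidic proton before the organolithium step and keeps the alcohol out of the later condensation and catalysis.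

**Step 10**
Reactants: 15 tert-butyl{[(2R,3R)-2-[4-(benzyloxy)-3-methoxyphenyl]-6-bromo-2,3-dihydro-1,4-benzodioxin-3-yl]methoxy}dimethylsilane
Product: 17 (2R,3R)-2-[4-(benzyloxy)-3-methoxyphenyl]-3-{[(tert-butyldimethylsilyl)oxy]methyl}-2,3-dihydro-1,4-benzodioxine-6-carbaldehyde, via the corresponding 6-lithio-benzodioxane 16 (not isolated)
Conditions: n-BuLi (1.1 equiv), THF, −78 °C; DMF, −78 → 0 °C; H2O
Reagents that add atoms: N,N-dimethylformamide, CN(C)C=O
Why: bromine–lithium exchange at −78 °C is much faster than any deprotonation, and formylation of the aryllithium with DMF (Bouveault) gives the aldehyde para to O1.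

**Step 11**
Reactants: 18 1-(2,4,6-trihydroxyphenyl)ethanone
Product: 19 1-[2,4-bis(benzyloxy)-6-hydroxyphenyl]ethanone
Conditions: BnBr (2.1 equiv), K2CO3 (2.2 equiv), DMF, rt
Reagents that add atoms: benzyl bromide, BrCc1ccccc1
Why: Williamson benzylation stops at the bis-ether because the last ortho-OH is hydrogen-bonded to the ketone and much less nucleophilic.

**Step 12**
Reactants: 19 1-[2,4-bis(benzyloxy)-6-hydroxyphenyl]ethanone
Product: 21 tert-butyl 3-[2,4-bis(benzyloxy)-6-hydroxyphenyl]-3-oxopropanoate, via the dilithium phenoxide-enolate of 19 20 (not isolated)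
Conditions: LiHMDS (3.3 equiv), THF, −78 °C; Boc2O (1.1 equiv), −78 → −20 °C; 1 M HCl
Reagents that add atoms: di-tert-butyl dicarbonate, CC(C)(C)OC(=O)OC(=O)OC(C)(C)C
Why: Claisen-type C-acylation of the ketone enolate carbon of the dianion (the more nucleophilic site), driven by deprotonation of the β-keto ester by the third equivalent of base; the tert-butyl ester and low temperature suppress lactonisation to a 4-hydroxycoumarin.

**Step 13**
Reactants: 17 (2R,3R)-2-[4-(benzyloxy)-3-methoxyphenyl]-3-{[(tert-butyldimethylsilyl)oxy]methyl}-2,3-dihydro-1,4-benzodioxine-6-carbaldehyde; 21 tert-butyl 3-[2,4-bis(benzyloxy)-6-hydroxyphenyl]-3-oxopropanoate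
Product: 22 tert-butyl 2-[2,4-bis(benzyloxy)-6-hydroxybenzoyl]-3-[(2R,3R)-2-[4-(benzyloxy)-3-methoxyphenyl]-3-{[(tert-butyldimethylsilyl)oxy]methyl}-2,3-dihydro-1,4-benzodioxin-6-yl]prop-2-enoate (E/Z mixture)
Conditions: piperidine (20 mol %), AcOH (20 mol %), 4 Å MS, PhMe, rt → 40 °C
Reagents that add atoms: none
Why: Knoevenagel (aldol) condensation, in which the doubly activated methylene of 21 adds to the iminium-activated aldehyde and dehydrates; this joins the two halves through the future C2–C3 bond, forms no stereocentre and leaves the non-enolisable benzodioxane centres alone.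

**Step 14**
Reactants: 22 tert-butyl 2-[2,4-bis(benzyloxy)-6-hydroxybenzoyl]-3-[(2R,3R)-2-[4-(benzyloxy)-3-methoxyphenyl]-3-{[(tert-butyldimethylsilyl)oxy]methyl}-2,3-dihydro-1,4-benzodioxin-6-yl]prop-2-enoate
Product: 26 (2S)-5,7-bis(benzyloxy)-2-[(2R,3R)-2-[4-(benzyloxy)-3-methoxyphenyl]-3-(hydroxymethyl)-2,3-dihydro-1,4-benzodioxin-6-yl]chroman-4-one, via the tert-butyl (2S,3R)-4-oxochromane-3-carboxylate 23 (not isolated), via the corresponding 4-oxochromane-3-carboxylic acid 24 (not isolated), via the TBS ether of 26 25 (not isolated)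
Conditions: 9-amino-9-deoxy-epi-quinidine N′-[3,5-bis(trifluoromethyl)phenyl]thiourea (10 mol %), PhMe, −25 °C; then TsOH·H2O (1 equiv), 80 °C; then MeOH, rt
Reagents that add atoms: none
Why: bifunctional thiourea/quinuclidine catalysis of the intramolecular oxa-Michael addition (thiourea binds the β-keto ester, the amine delivers the phenol to one alkene face) sets C2 as S under catalyst control; acid then cleaves the tert-butyl ester, the β-keto acid decarboxylates without touching C2, and methanolysis removes the TBS group. The quinidine-derived pseudoenantiomer is the one assigned here to the 2S series (the quinine-derived one gives 2R); this assignment is from memory and must be confirmed by CD on the first run.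

**Step 15**
Reactants: 26 (2S)-5,7-bis(benzyloxy)-2-[(2R,3R)-2-[4-(benzyloxy)-3-methoxyphenyl]-3-(hydroxymethyl)-2,3-dihydro-1,4-benzodioxin-6-yl]chroman-4-one
Product: 27 silandrin
Conditions: H2 (1 atm), 10 % Pd/C, EtOAc–MeOH, rt, stopped at full conversion
Reagents that add atoms: none
Why: hydrogenolysis of the three aryl benzyl ethers is neutral, so the flavanone cannot ring-open and racemise, and it is much faster than cleavage of the two cyclic benzylic C–O bonds; no stereocentre is touched.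

**Compound list**
1 | 5-bromo-2-hydroxybenzaldehyde | O=Cc1cc(Br)ccc1O | starting material
2 | 5-bromo-2-(methoxymethoxy)benzaldehyde | COCOc1ccc(Br)cc1C=O | intermediate
3 | 5-bromo-2-(methoxymethoxy)phenyl formate | COCOc1ccc(Br)cc1OC=O | intermediate (not isolated)
4 | 5-bromo-2-(methoxymethoxy)phenol | COCOc1ccc(Br)cc1O | intermediate
5 | methyl (S)-2,2-dimethyl-1,3-dioxolane-4-carboxylate | COC(=O)[C@@H]1COC(C)(C)O1 | starting material
6 | methyl (S)-2,3-dihydroxypropanoate | COC(=O)[C@@H](O)CO | intermediate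
7 | methyl (S)-3-[(tert-butyldimethylsilyl)oxy]-2-hydroxypropanoate | COC(=O)[C@@H](O)CO[Si](C)(C)C(C)(C)C | intermediate
8 | methyl (R)-2-[5-bromo-2-(methoxymethoxy)phenoxy]-3-[(tert-butyldimethylsilyl)oxy]propanoate | COC(=O)[C@H](Oc1cc(Br)ccc1OCOC)CO[Si](C)(C)C(C)(C)C | intermediate
9 | (R)-2-[5-bromo-2-(methoxymethoxy)phenoxy]-3-[(tert-butyldimethylsilyl)oxy]propanal | O=C[C@H](Oc1cc(Br)ccc1OCOC)CO[Si](C)(C)C(C)(C)C | intermediate
10 | 1-(benzyloxy)-4-bromo-2-methoxybenzene | COc1cc(Br)ccc1OCc1ccccc1 | starting material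
11 | [4-(benzyloxy)-3-methoxyphenyl]magnesium bromide | COc1cc([Mg]Br)ccc1OCc1ccccc1 | intermediate (not isolated)
12 | (1RS,2R)-1-[4-(benzyloxy)-3-methoxyphenyl]-2-[5-bromo-2-(methoxymethoxy)phenoxy]-3-[(tert-butyldimethylsilyl)oxy]propan-1-ol (C1 epimer mixture) | COc1cc(C(O)[C@H](Oc2cc(Br)ccc2OCOC)CO[Si](C)(C)C(C)(C)C)ccc1OCc1ccccc1 | intermediate
13 | (1RS,2R)-1-[4-(benzyloxy)-3-methoxyphenyl]-2-(5-bromo-2-hydroxyphenoxy)propane-1,3-diol | COc1cc(C(O)[C@H](Oc2cc(Br)ccc2O)CO)ccc1OCc1ccccc1 | intermediate (not isolated)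
14 | [(2R,3R)-2-[4-(benzyloxy)-3-methoxyphenyl]-6-bromo-2,3-dihydro-1,4-benzodioxin-3-yl]methanol (trans) | COc1cc([C@H]2Oc3ccc(Br)cc3O[C@@H]2CO)ccc1OCc1ccccc1 | intermediate
15 | tert-butyl{[(2R,3R)-2-[4-(benzyloxy)-3-methoxyphenyl]-6-bromo-2,3-dihydro-1,4-benzodioxin-3-yl]methoxy}dimethylsilane | COc1cc([C@H]2Oc3ccc(Br)cc3O[C@@H]2CO[Si](C)(C)C(C)(C)C)ccc1OCc1ccccc1 | intermediate
16 | {(2R,3R)-2-[4-(benzyloxy)-3-methoxyphenyl]-3-{[(tert-butyldimethylsilyl)oxy]methyl}-2,3-dihydro-1,4-benzodioxin-6-yl}lithium | COc1cc([C@H]2Oc3ccc([Li])cc3O[C@@H]2CO[Si](C)(C)C(C)(C)C)ccc1OCc1ccccc1 | intermediate (not isolated)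
17 | (2R,3R)-2-[4-(benzyloxy)-3-methoxyphenyl]-3-{[(tert-butyldimethylsilyl)oxy]methyl}-2,3-dihydro-1,4-benzodioxine-6-carbaldehyde | COc1cc([C@H]2Oc3ccc(C=O)cc3O[C@@H]2CO[Si](C)(C)C(C)(C)C)ccc1OCc1ccccc1 | intermediate
18 | 1-(2,4,6-trihydroxyphenyl)ethanone | CC(=O)c1c(O)cc(O)cc1O | starting material
19 | 1-[2,4-bis(benzyloxy)-6-hydroxyphenyl]ethanone | CC(=O)c1c(O)cc(OCc2ccccc2)cc1OCc1ccccc1 | intermediate
20 | dilithium phenoxide-enolate of 19 | [Li]OC(=C)c1c(O[Li])cc(OCc2ccccc2)cc1OCc1ccccc1 | intermediate (not isolated)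
21 | tert-butyl 3-[2,4-bis(benzyloxy)-6-hydroxyphenyl]-3-oxopropanoate | CC(C)(C)OC(=O)CC(=O)c1c(O)cc(OCc2ccccc2)cc1OCc1ccccc1 | intermediate
22 | tert-butyl 2-[2,4-bis(benzyloxy)-6-hydroxybenzoyl]-3-[(2R,3R)-2-[4-(benzyloxy)-3-methoxyphenyl]-3-{[(tert-butyldimethylsilyl)oxy]methyl}-2,3-dihydro-1,4-benzodioxin-6-yl]prop-2-enoate (E/Z mixture, alkene geometry left open) | COc1cc([C@H]2Oc3ccc(C=C(C(=O)OC(C)(C)C)C(=O)c4c(O)cc(OCc5ccccc5)cc4OCc4ccccc4)cc3O[C@@H]2CO[Si](C)(C)C(C)(C)C)ccc1OCc1ccccc1 | intermediate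
23 | tert-butyl (2S,3R)-5,7-bis(benzyloxy)-2-[(2R,3R)-2-[4-(benzyloxy)-3-methoxyphenyl]-3-{[(tert-butyldimethylsilyl)oxy]methyl}-2,3-dihydro-1,4-benzodioxin-6-yl]-4-oxochromane-3-carboxylate (trans shown; C3 is labile) | COc1cc([C@H]2Oc3ccc([C@@H]4[C@@H](C(=O)OC(C)(C)C)C(=O)c5c(OCc6ccccc6)cc(OCc6ccccc6)cc5O4)cc3O[C@@H]2CO[Si](C)(C)C(C)(C)C)ccc1OCc1ccccc1 | intermediate (not isolated)
24 | (2S,3R)-5,7-bis(benzyloxy)-2-[(2R,3R)-2-[4-(benzyloxy)-3-methoxyphenyl]-3-{[(tert-butyldimethylsilyl)oxy]methyl}-2,3-dihydro-1,4-benzodioxin-6-yl]-4-oxochromane-3-carboxylic acid | COc1cc([C@H]2Oc3ccc([C@@H]4[C@@H](C(=O)O)C(=O)c5c(OCc6ccccc6)cc(OCc6ccccc6)cc5O4)cc3O[C@@H]2CO[Si](C)(C)C(C)(C)C)ccc1OCc1ccccc1 | intermediate (not isolated)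
25 | (2S)-5,7-bis(benzyloxy)-2-[(2R,3R)-2-[4-(benzyloxy)-3-methoxyphenyl]-3-{[(tert-butyldimethylsilyl)oxy]methyl}-2,3-dihydro-1,4-benzodioxin-6-yl]chroman-4-one | COc1cc([C@H]2Oc3ccc([C@@H]4CC(=O)c5c(OCc6ccccc6)cc(OCc6ccccc6)cc5O4)cc3O[C@@H]2CO[Si](C)(C)C(C)(C)C)ccc1OCc1ccccc1 | intermediate (not isolated)
26 | (2S)-5,7-bis(benzyloxy)-2-[(2R,3R)-2-[4-(benzyloxy)-3-methoxyphenyl]-3-(hydroxymethyl)-2,3-dihydro-1,4-benzodioxin-6-yl]chroman-4-one | COc1cc([C@H]2Oc3ccc([C@@H]4CC(=O)c5c(OCc6ccccc6)cc(OCc6ccccc6)cc5O4)cc3O[C@@H]2CO)ccc1OCc1ccccc1 | intermediate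
27 | silandrin, (2S)-5,7-dihydroxy-2-[(2R,3R)-2-(4-hydroxy-3-methoxyphenyl)-3-(hydroxymethyl)-2,3-dihydro-1,4-benzodioxin-6-yl]chroman-4-one | COc1cc([C@H]2Oc3ccc([C@@H]4CC(=O)c5c(O)cc(O)cc5O4)cc3O[C@@H]2CO)ccc1O | target

**Totals**
Total steps: 15. Longest linear sequence: 11 steps (1 → 2 → 5 → 6 → 7 → 8 → 9 → 10 → 13 → 14 → 15; the branch through steps 3 and 4 is equally long).

**Steps most likely to fail, with fallbacks**

Step 14 (catalytic oxa-Michael, decarboxylation). The 6′-benzyloxy-substituted alkylidene is an extrapolation for this catalyst class, and acid at 80 °C could erode C2. A diastereomer ratio near 9:1 is a realistic outcome, so the minor (2R) isomer would have to be removed from 26 by crystallisation or preparative HPLC. The fallback sets out from aldehyde 17 and acetophenone 19. A Claisen–Schmidt aldol condensation (KOH, EtOH–THF, rt) gives the (E)-2′-hydroxychalcone F1. NaOAc in refluxing EtOH closes it without selectivity to a 1:1 mixture of 25 and its C2 epimer, the (2R)-flavanone F2. A kinetic resolution by Rh-catalysed asymmetric transfer hydrogenation ([Cp*RhCl((R,R)-TsDPEN)], HCO2H/Et3N, EtOAc, rt, stopped near 52 % conversion) reduces only F2, anti to its aryl group, to the (2R,4R)-cis-flavan-4-ol F3. F3 is separated by chromatography from untouched 25, where the fallback comes back to the route (TsOH, MeOH to 26). F3 can be recycled by Dess–Martin oxidation to F2 and re-equilibration with NaOAc.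

Step 12 (C-acylation of the dianion). O-acylation of the phenoxide or enolate oxygen, or lactonisation, may compete. The fallback sets out from 19. Boc2O, Et3N and catalytic DMAP in CH2Cl2 give the 2-acetyl-3,5-bis(benzyloxy)phenyl tert-butyl carbonate F4. LiHMDS (2.2 equiv, THF, −78 → 0 °C) then moves the Boc group from oxygen to the enolate carbon in a Baker–Venkataraman-type intramolecular acyl transfer. Acidic quench gives 21, where the fallback comes back to the route.

Step 6 (and the use of 9 in step 7). The α-aryloxy, β-silyloxy aldehyde can epimerise or eliminate, and DIBAL can over-reduce. The fallback sets out from ester 8. Me(MeO)NH·HCl with AlMe3 (CH2Cl2, 0 °C → rt) gives the (R)-Weinreb amide F5. Grignard reagent 11 (THF, 0 °C) adds once to give the (R)-α-aryloxy aryl ketone F6. F6 is reduced at once with NaBH4 (MeOH–THF, −20 °C) to 12, where the fallback comes back to the route; either carbinol epimer serves in step 8.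

**Further compounds**
F1 | step 14 | (E)-1-[2,4-bis(benzyloxy)-6-hydroxyphenyl]-3-[(2R,3R)-2-[4-(benzyloxy)-3-methoxyphenyl]-3-{[(tert-butyldimethylsilyl)oxy]methyl}-2,3-dihydro-1,4-benzodioxin-6-yl]prop-2-en-1-one | COc1cc([C@H]2Oc3ccc(/C=C/C(=O)c4c(O)cc(OCc5ccccc5)cc4OCc4ccccc4)cc3O[C@@H]2CO[Si](C)(C)C(C)(C)C)ccc1OCc1ccccc1
F2 | step 14 | (2R)-5,7-bis(benzyloxy)-2-[(2R,3R)-2-[4-(benzyloxy)-3-methoxyphenyl]-3-{[(tert-butyldimethylsilyl)oxy]methyl}-2,3-dihydro-1,4-benzodioxin-6-yl]chroman-4-one | COc1cc([C@H]2Oc3ccc([C@H]4CC(=O)c5c(OCc6ccccc6)cc(OCc6ccccc6)cc5O4)cc3O[C@@H]2CO[Si](C)(C)C(C)(C)C)ccc1OCc1ccccc1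
F3 | step 14 | (2R,4R)-5,7-bis(benzyloxy)-2-[(2R,3R)-2-[4-(benzyloxy)-3-methoxyphenyl]-3-{[(tert-butyldimethylsilyl)oxy]methyl}-2,3-dihydro-1,4-benzodioxin-6-yl]chroman-4-ol | COc1cc([C@H]2Oc3ccc([C@H]4C[C@@H](O)c5c(OCc6ccccc6)cc(OCc6ccccc6)cc5O4)cc3O[C@@H]2CO[Si](C)(C)C(C)(C)C)ccc1OCc1ccccc1
F4 | step 12 | 2-acetyl-3,5-bis(benzyloxy)phenyl tert-butyl carbonate | CC(=O)c1c(OC(=O)OC(C)(C)C)cc(OCc2ccccc2)cc1OCc1ccccc1
F5 | step 6 | (R)-2-[5-bromo-2-(methoxymethoxy)phenoxy]-3-[(tert-butyldimethylsilyl)oxy]-N-methoxy-N-methylpropanamide | CON(C)C(=O)[C@H](Oc1cc(Br)ccc1OCOC)CO[Si](C)(C)C(C)(C)C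
F6 | step 6 | (R)-1-[4-(benzyloxy)-3-methoxyphenyl]-2-[5-bromo-2-(methoxymethoxy)phenoxy]-3-[(tert-butyldimethylsilyl)oxy]propan-1-one | COc1cc(C(=O)[C@H](Oc2cc(Br)ccc2OCOC)CO[Si](C)(C)C(C)(C)C)ccc1OCc1ccccc1
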